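**Plan**

- Retrosynthesis: the two acetates come off first, then the chain is cut at C11–C12 (C11 alkylborane plus a C12–C16 allylic bromide) and C11 is cut from C9. Ring A is then opened at C3–C4, and C1 and the C10 methyl are cut from C10, which leaves (R)-carvone.
- Forward: ring B is carvone itself (C7=C8, C8 methyl, C9 carbonyl). C10 is made quaternary by methylation and an acrolein aldol, ring A closes by a hydrogen-atom-transfer radical cyclisation, the C1 oxygen is removed, C11 is added and the side chain is joined last.
- Enabling feature: the gem-dimethyl carbon C4 lies next to ring-fusion carbon C5 and is the isopropenyl carbon of carvone. One hydrogen atom added to its CH2 gives a tertiary C4 radical within reach of C3 of an acryloyl group on C10.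
- Stereochemistry: C5 comes from (R)-carvone; C10 from aldol attack anti to the isopropenyl group, which also fixes the trans fusion; C9 from hydroboration on the α face; C14 from methyl (R)-2,2-dimethyl-1,3-dioxolane-4-carboxylate.

Key step: step 4

Remark: labdane numbering is used for all bicyclic intermediates, and the target is read as the normal-series labdane (5S,9S,10S; 5α-H, 9α-H, 10β-CH3) with 14S. Centres that are erased again (the C6 methine after the methylation, the carbinol after the aldol) may be carried as mixtures.

**Route**

Step 1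
Reactants: 1 (R)-carvone; 2 iodomethane
Product: 4 trans-6-methylcarvone [(5R,6S)-2,6-dimethyl-5-(prop-1-en-2-yl)cyclohex-2-en-1-one], via lithium dienolate 3 (not isolated)
Conditions: LiN(iPr)2, THF, −78 °C; then MeI, −78 to 0 °C
Reagents that add atoms: iodomethane (compound 2), CI
Why: Kinetic α′-deprotonation gives the cross-conjugated dienolate, which is methylated (SN2 enolate alkylation) mainly anti to the isopropenyl group; the C6 configuration does not matter because C6 is planarised again in step 2.

Step 2
Reactants: 4 trans-6-methylcarvone; 5 acrolein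
Product: 7 6-(1-hydroxyprop-2-en-1-yl)-6-methylcarvone (hydroxyallyl trans and methyl cis to isopropenyl; both carbinol epimers), via lithium enolate 6 (not isolated)
Conditions: LiN(iPr)2, THF, −78 °C; then acrolein, −78 °C; AcOH quench at −78 °C
Reagents that add atoms: acrolein (compound 5), C=CC=O
Why: The tetrasubstituted lithium enolate undergoes aldol 1,2-addition to acrolein on the face anti to the C5 isopropenyl group, which sets the quaternary centre (future C10) as in the second alkylation of 6-alkylcarvones; the cold acidic quench prevents retro-aldol cleavage.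

Step 3
Reactants: 7 6-(1-hydroxyprop-2-en-1-yl)-6-methylcarvone
Product: 8 (5S,6R)-2,6-dimethyl-6-(prop-2-enoyl)-5-(prop-1-en-2-yl)cyclohex-2-en-1-one (acryloyl trans to isopropenyl)
Conditions: Dess–Martin periodinane, CH2Cl2, 0 °C to rt
Reagents that add atoms: none
Why: Dess–Martin oxidation converts the secondary allylic alcohol into the vinyl ketone under non-basic conditions that spare the Michael-sensitive and retro-Claisen-prone product and remove the stray carbinol centre.

Step 4
Reactants: 8 6-acryloyl-6-methylcarvone
Product: 9 11-nordrim-7-ene-1,9-dione (trans-fused; 5α-H, 10β-CH3)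
Conditions: Fe(acac)3 (0.3 equiv), PhSiH3 (2.5 equiv), EtOH/ethylene glycol 5:1, 0.02 M, 60 °C
Reagents that add atoms: none
Why: Fe(acac)3 and PhSiH3 in ethanol form an iron hydride that transfers a hydrogen atom to the CH2 terminus of the isopropenyl group; the tertiary C4 radical adds to the terminal carbon C3 of the acryloyl group, forming C3–C4, and the α-keto radical at C2 is reduced by divalent iron to the enolate and protonated by the solvent. The closest known reaction type is the iron-hydride reductive olefin–enone coupling, used here intramolecularly as a radical conjugate addition. Ring A closes in the 6-endo-trig mode, the only one that joins the nucleophilic radical to the electron-poor β-carbon. No stereocentre is created, since C4 carries two methyl groups and C2 and C3 are methylene; the trans fusion is already fixed by the trans relation of the isopropenyl and acryloyl groups at C5 and C10. The step needs hydrogen-atom transfer to the isopropenyl group and not to either enone, which the electron-rich 1,1-disubstituted alkene secures, and 6-endo instead of 5-exo attack, which polarity matching and the unsubstituted terminus secure. High dilution should keep the vinyl ketone from oligomerising.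

Step 5
Reactants: 9 11-nordrim-7-ene-1,9-dione
Product: 11 9-oxo-11-nordrima-1,7-dien-1-yl trifluoromethanesulfonate, via potassium enolate 10 (not isolated)
Conditions: KN(SiMe3)2, THF, −78 °C; then PhNTf2, −78 to 0 °C
Reagents that add atoms: N-phenylbis(trifluoromethanesulfonimide), O=S(=O)(N(c1ccccc1)S(=O)(=O)C(F)(F)F)C(F)(F)F
Why: C2 is the only enolisable α-position (C10 is quaternary and the enone offers only γ-hydrogens), so kinetic deprotonation and O-sulfonylation give the C1 enol triflate regioselectively (enol triflate formation).

Step 6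
Reactants: 11 enol triflate
Product: 12 11-nordrima-1,7-dien-9-one
Conditions: Pd(OAc)2 (5 mol %), PPh3, HCO2H, Bu3N, DMF, 60 °C
Reagents that add atoms: none
Why: Palladium-catalysed formate reduction of the enol triflate (oxidative addition to zerovalent palladium, formate-to-hydride exchange with loss of CO2, reductive elimination) replaces the C1 oxygen by hydrogen and leaves the enone untouched.

Step 7
Reactants: 12 11-nordrima-1,7-dien-9-one
Product: 13 11-nordrim-7-en-9-one
Conditions: H2 (1 atm), RhCl(PPh3)3 (5 mol %), benzene, rt
Reagents that add atoms: none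
Why: Homogeneous hydrogenation with RhCl(PPh3)3 reduces the cis-disubstituted C1=C2 alkene much faster than the trisubstituted conjugated C7=C8 alkene, the same discrimination that allows selective hydrogenation of the isopropenyl group of carvone.

Step 8
Reactants: 13 11-nordrim-7-en-9-one
Product: 14 drima-7,9(11)-diene
Conditions: Ph3PCH3Br, KOtBu, toluene, 90 °C
Reagents that add atoms: methyltriphenylphosphonium bromide, C[P+](c1ccccc1)(c1ccccc1)c1ccccc1.[Br-]
Why: Wittig methylenation with excess ylide at elevated temperature is the standard method for hindered ketones, and the C9 carbonyl has no α-hydrogen on C10 that could divert the ylide into enolisation.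

Step 9
Reactants: 15 methyl (R)-2,2-dimethyl-1,3-dioxolane-4-carboxylate
Product: 17 (4S)-2,2-dimethyl-4-[3-(trimethylsilyl)prop-1-en-2-yl]-1,3-dioxolane, via bis(silylmethyl)carbinol 16 (not isolated)
Conditions: Me3SiCH2MgCl (3 equiv), CeCl3 (3 equiv), THF, −78 °C to rt; then silica gel, CH2Cl2, rt
Reagents that add atoms: (trimethylsilyl)methylmagnesium chloride, C[Si](C)(C)C[Mg]Cl
Why: Double addition of the weakly basic organocerium reagent to the ester followed by Peterson elimination gives the 2-substituted allylsilane; the dioxolane stereocentre is not touched and its descriptor changes from R to S only through the priority rules.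

Step 10
Reactants: 17 allylsilane
Product: 18 (4S)-4-(3-bromoprop-1-en-2-yl)-2,2-dimethyl-1,3-dioxolane
Conditions: NBS, CH2Cl2, −78 °C
Reagents that add atoms: N-bromosuccinimide, O=C1CCC(=O)N1Br
Why: Electrophilic bromodesilylation (SE2′) places bromine on the terminal alkene carbon and expels the silyl group from the β-silyl cation; the allyl shift is degenerate for this 2-substituted unit and the acetonide tolerates the neutral conditions.

Step 11
Reactants: 14 drima-7,9(11)-diene; 18 allylic bromide
Product: 21 (14S)-14,15-O-isopropylidenelabda-7,13(16)-diene-14,15-diol, via alkylborane 19 (not isolated), via potassium borate 20 (not isolated)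
Conditions: 9-BBN, THF, 60 °C; then KOtBu, rt; then CuOAc (10 mol %), 18, THF, 60 °C
Reagents that add atoms: none
Why: 9-BBN adds to the terminal, least hindered alkene of the diene with boron on C11 and hydrogen delivered syn to C9 from the α face opposite the axial C10 methyl, which sets 9α-H (9S); the tert-butoxy borate then passes its primary alkyl group to monovalent copper and the alkylcopper substitutes the allylic bromide (copper-catalysed allyl–alkyl coupling of an alkyl-9-BBN, where SN2 and SN2′ paths give the same product).

Step 12
Reactants: 21 acetonide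
Product: 22 (14S)-labda-7,13(16)-diene-14,15-diol
Conditions: AcOH/H2O/THF 4:1:1, 45 °C
Reagents that add atoms: none
Why: Mild aqueous acid hydrolyses the isopropylidene acetal without ionising the secondary allylic C14–O bond or moving the C7=C8 and C13=C16 alkenes.

Step 13
Reactants: 22 diol
Product: 23 (14S)-labda-7,13(16)-diene-14,15-diyl diacetate
Conditions: Ac2O, pyridine, DMAP (cat.), CH2Cl2, rt
Reagents that add atoms: acetic anhydride, CC(=O)OC(C)=O
Why: DMAP-catalysed acetylation esterifies the primary and the secondary allylic hydroxyl groups at oxygen, so C14 keeps its configuration.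

**Compound list**

1 | (R)-carvone | CC1=CC[C@@H](C(C)=C)CC1=O | starting material
2 | iodomethane | CI | starting material
3 | lithium dienolate of carvone (C1–OLi, C1=C6) | CC1=CC[C@@H](C(C)=C)C=C1O[Li] | intermediate
4 | trans-6-methylcarvone, (5R,6S) | O=C1C(C)=CC[C@@H](C(C)=C)[C@@H]1C | intermediate
5 | acrolein | C=CC=O | starting material
6 | lithium enolate of 4 (C1–OLi, C1=C6) | CC1=CC[C@@H](C(C)=C)C(C)=C1O[Li] | intermediate
7 | 6-(1-hydroxyprop-2-en-1-yl)-6-methylcarvone, hydroxyallyl trans to isopropenyl, carbinol epimers | O=C1C(C)=CC[C@@H](C(C)=C)[C@]1(C)C(O)C=C | intermediate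
8 | (5S,6R)-2,6-dimethyl-6-(prop-2-enoyl)-5-(prop-1-en-2-yl)cyclohex-2-en-1-one | O=C1C(C)=CC[C@@H](C(C)=C)[C@]1(C)C(=O)C=C | intermediate
9 | 11-nordrim-7-ene-1,9-dione, trans-fused | O=C1C(C)=CC[C@H]2C(C)(C)CCC(=O)[C@]12C | intermediate
10 | potassium C1(2)-enolate of 9 | O=C1C(C)=CC[C@H]2C(C)(C)CC=C(O[K])[C@]12C | intermediate
11 | 9-oxo-11-nordrima-1,7-dien-1-yl trifluoromethanesulfonate | O=C1C(C)=CC[C@H]2C(C)(C)CC=C(OS(=O)(=O)C(F)(F)F)[C@]12C | intermediate
12 | 11-nordrima-1,7-dien-9-one | O=C1C(C)=CC[C@H]2C(C)(C)CC=C[C@]12C | intermediate
13 | 11-nordrim-7-en-9-one | O=C1C(C)=CC[C@H]2C(C)(C)CCC[C@]12C | intermediate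
14 | drima-7,9(11)-diene | C=C1C(C)=CC[C@H]2C(C)(C)CCC[C@]12C | intermediate
15 | methyl (R)-2,2-dimethyl-1,3-dioxolane-4-carboxylate | COC(=O)[C@H]1COC(C)(C)O1 | starting material
16 | 2-[(4R)-2,2-dimethyl-1,3-dioxolan-4-yl]-1,3-bis(trimethylsilyl)propan-2-ol | C[Si](C)(C)CC(O)(C[Si](C)(C)C)[C@H]1COC(C)(C)O1 | intermediate
17 | (4S)-2,2-dimethyl-4-[3-(trimethylsilyl)prop-1-en-2-yl]-1,3-dioxolane | C=C(C[Si](C)(C)C)[C@H]1COC(C)(C)O1 | intermediate
18 | (4S)-4-(3-bromoprop-1-en-2-yl)-2,2-dimethyl-1,3-dioxolane | C=C(CBr)[C@H]1COC(C)(C)O1 | intermediate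
19 | 9-(drim-7-en-11-yl)-9-borabicyclo[3.3.1]nonane, 9α-H | C(B1C2CCCC1CCC2)[C@H]1C(C)=CC[C@H]2C(C)(C)CCC[C@]12C | intermediate
20 | potassium tert-butoxy(drim-7-en-11-yl)borate of 9-borabicyclo[3.3.1]nonane | [K+].CC(C)(C)O[B-]1(C[C@H]2C(C)=CC[C@H]3C(C)(C)CCC[C@]23C)C4CCCC1CCC4 | intermediate
21 | (14S)-14,15-O-isopropylidenelabda-7,13(16)-diene-14,15-diol | C=C(CC[C@H]1C(C)=CC[C@H]2C(C)(C)CCC[C@]12C)[C@H]1COC(C)(C)O1 | intermediate
22 | (14S)-labda-7,13(16)-diene-14,15-diol | C=C(CC[C@H]1C(C)=CC[C@H]2C(C)(C)CCC[C@]12C)[C@@H](CO)O | intermediate
23 | (14S)-labda-7,13(16)-diene-14,15-diyl diacetate | C=C(CC[C@H]1C(C)=CC[C@H]2C(C)(C)CCC[C@]12C)[C@@H](COC(C)=O)OC(C)=O | target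

**Step count**

Total step count: 13 (11 in the main line, 2 for the side-chain fragment).
Longest linear sequence: 11 steps, from (R)-carvone through steps 1–8 and 11–13.

**Steps most likely to fail**

Step 11. The β-branched, neopentyl-like alkyl group may pass from boron to copper too slowly, so that protodeboronation or consumption of the bromide by alkoxide overtakes the coupling. The fallback sets out from 14 and returns at 21, replacing the borate by an organolithium. Hydroboration of 14 with 9-BBN to the same borane 19 and oxidation (NaOH, H2O2) should give drimenol F1. Iodination (I2, PPh3, imidazole, CH2Cl2) should give 11-iododrim-7-ene F2. Iodine–lithium exchange (t-BuLi, Et2O/pentane, −78 °C) should give drim-7-en-11-yllithium F3, which is allylated with 18 under CuI catalysis (10 mol %, THF, −78 to 0 °C) to give 21.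

Step 4. The acryloyl group may oligomerise or be reduced at its own alkene before the tertiary radical forms and closes ring A, or the isopropenyl group may simply be hydrogenated. The fallback sets out from 4 and returns at 14; it keeps the C3–C4 radical closure but uses a sturdier acceptor and never places oxygen on C1, so steps 5–7 fall away. Enolate 6 is alkylated with the known 3-bromo-2-(phenylsulfonyl)prop-1-ene (THF, −78 °C, anti to isopropenyl) to give 6-methyl-6-[2-(phenylsulfonyl)prop-2-en-1-yl]carvone F4. Fe(acac)3 and PhSiH3 in EtOH should then close ring A 6-endo onto the vinyl sulfone to give 2-(phenylsulfonyl)-11-nordrim-7-en-9-one F5 as C2 epimers. Wittig methylenation (Ph3PCH3Br, KOtBu) gives 2-(phenylsulfonyl)drima-7,9(11)-diene F6, and reductive desulfonylation (Mg, MeOH, cat. HgCl2) gives 14.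

Step 7. The hydrogenation may lose chemoselectivity, either stalling at the alkene beside the quaternary carbon or running on into the conjugated C7=C8 alkene. The fallback sets out from 9 and returns at 13, removing the C1 oxygen by a radical deoxygenation in place of steps 5–7. NaBH4 (EtOH, −20 °C) should reduce the saturated C1 ketone in preference to the enone and give 1β-hydroxy-11-nordrim-7-en-9-one F7 (either epimer serves). Thiocarbonyldiimidazole with DMAP (1,2-dichloroethane, 80 °C) gives O-(9-oxo-11-nordrim-7-en-1β-yl) 1H-imidazole-1-carbothioate F8. Barton–McCombie reduction (Bu3SnH kept concentrated to outrun a 1,2-acyl shift of the C1 radical, AIBN, toluene, 90 °C) gives 13.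

Further compounds
F1 | step 11 | drimenol (drim-7-en-11-ol) | OC[C@H]1C(C)=CC[C@H]2C(C)(C)CCC[C@]12C
F2 | step 11 | 11-iododrim-7-ene | IC[C@H]1C(C)=CC[C@H]2C(C)(C)CCC[C@]12C
F3 | step 11 | drim-7-en-11-yllithium | [Li]C[C@H]1C(C)=CC[C@H]2C(C)(C)CCC[C@]12C
F4 | step 4 | 6-methyl-6-[2-(phenylsulfonyl)prop-2-en-1-yl]carvone, sulfonylallyl trans to isopropenyl | O=C1C(C)=CC[C@@H](C(C)=C)[C@]1(C)CC(=C)S(=O)(=O)c2ccccc2
F5 | step 4 | 2-(phenylsulfonyl)-11-nordrim-7-en-9-one, C2 epimers | O=C1C(C)=CC[C@H]2C(C)(C)CC(S(=O)(=O)c3ccccc3)C[C@]12C
F6 | step 4 | 2-(phenylsulfonyl)drima-7,9(11)-diene, C2 epimers | C=C1C(C)=CC[C@H]2C(C)(C)CC(S(=O)(=O)c3ccccc3)C[C@]12C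
F7 | step 7 | 1β-hydroxy-11-nordrim-7-en-9-one | O=C1C(C)=CC[C@H]2C(C)(C)CC[C@@H](O)[C@]12C
F8 | step 7 | O-(9-oxo-11-nordrim-7-en-1β-yl) 1H-imidazole-1-carbothioate | O=C1C(C)=CC[C@H]2C(C)(C)CC[C@@H](OC(=S)n3ccnc3)[C@]12C
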